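The target's ring B (C5–C10) is a disguised quinone. C8 and C10 bear methyl groups, C6 bears oxygen and C9 carries the side chain, so 2,6-dimethyl-1,4-benzoquinone maps onto it with C6 and C9 as the carbonyl carbons. The route rests on closing ring A (C1–C5, C10) onto this flat quinone. One catalytic enantioselective [4+2] annulation forms C1–C10 and C4–C5 and sets C4, C5 and C10, two of them quaternary. Its partner is a geometrically pure (E)-4-methyl-5-silyloxy-2-(triisopropylsilyloxy)penta-1,3-diene. C5 is then epimerised and ring B is oxygenated from its α face. C11–C12 enter by an intramolecular Wittig reaction, and a Negishi coupling joins a chiral-pool butenolide iodide.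

Key step: step 4

Numbering: decalin C1–C10 (ring A = C1–C5 and C10, ring B = C5–C10), chain C11–C15, butenolide C16–C19, C20 = CH3 on C10, C21 = CH3 and C22 = CH2O on C4, C23 = CH3 on C8. β is the face of C20.

Assumption: the catalyst made from (R)-α,α-diphenylprolinol is taken to leave open the quinone face that leads to 10β-CH3; if the sense is the reverse, the catalyst from the (S)-amino alcohol is used and nothing else changes.

Step 1
Reactants: 1 1-(tert-butyldimethylsilyloxy)propan-2-one; 2 ethyl (triphenylphosphoranylidene)acetate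
Product: 3 ethyl (E)-4-(tert-butyldimethylsilyloxy)-3-methylbut-2-enoate
Conditions: toluene, reflux; chromatography to remove any Z isomer
Reagents that add atoms: none
Why: Wittig olefination of an α-silyloxy ketone with a stabilised ylide is a known E-selective entry to 4-oxygenated 3-methylbut-2-enoates (CH2OTBS trans to the carbonyl group), so the later diene geometry is fixed and purified here.

Step 2
Reactants: 3 ethyl (E)-4-(tert-butyldimethylsilyloxy)-3-methylbut-2-enoate
Product: 5 (E)-5-(tert-butyldimethylsilyloxy)-4-methylpent-3-en-2-one, via Weinreb amide 4 (not isolated)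
Conditions: MeNH(OMe)·HCl, i-PrMgCl, THF, −20 °C; then MeMgBr, −20 → 0 °C
Reagents that add atoms: methylmagnesium bromide, C[Mg]Br; N,O-dimethylhydroxylamine hydrochloride, CNOC.Cl (its atoms stay only in 4)
Why: One-pot Weinreb ketone synthesis, in which the magnesium amide converts the ester into 4 and the chelated adduct of 4 with MeMgBr stops at the ketone, while the trisubstituted E alkene is not touched.

Step 3
Reactants: 5 (E)-5-(tert-butyldimethylsilyloxy)-4-methylpent-3-en-2-one
Product: 6 (E)-5-(tert-butyldimethylsilyloxy)-4-methyl-2-(triisopropylsilyloxy)penta-1,3-diene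
Conditions: TIPSOTf, Et3N, CH2Cl2, 0 °C → rt
Reagents that add atoms: triisopropylsilyl triflate, CC(C)[Si](C(C)C)(C(C)C)OS(=O)(=O)C(F)(F)F
Why: Soft enolisation with a silyl triflate and an amine deprotonates the acetyl methyl group and gives the cross-conjugated 2-silyloxydiene, as known for mesityl oxide, with the C3=C4 geometry unchanged; C22–O is carried as a TBS ether because it binds the boron cation less than an alkyl ether and needs no hydrogenolysis later.

Step 4
Reactants: 6 (E)-5-(tert-butyldimethylsilyloxy)-4-methyl-2-(triisopropylsilyloxy)penta-1,3-diene; 7 2,6-dimethyl-1,4-benzoquinone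
Product: 8 cis-fused enedione adduct (2-OTIPS Δ2; Δ7-6,9-dione; 4β-CH3; 4α-CH2OTBS; 5β-H; 10β-CH3)
Conditions: B-o-tolyl oxazaborolidine from (R)-α,α-diphenylprolinol (20 mol %), Tf2NH (20 mol %), CH2Cl2, −78 → −40 °C
Reagents that add atoms: none
Why: Proposed new method: the boron cation binds the unflanked, more basic C6 carbonyl (supported by a C5–H···O contact), C10 becomes the electrophilic β-carbon, and the enol-ether terminus C1 attacks it first in a strongly asynchronous endo [4+2] process that may turn into Mukaiyama–Michael addition followed by Michael attack of the C5 boron enolate on C4. The closest known reaction type is the oxazaborolidinium-catalysed Diels–Alder reaction of 2-silyloxybutadienes with 2,6-disubstituted quinones, and the new element is a diene terminus that carries two substituents. Ring A closes as a six-membered ring by [4+2] cycloaddition, suprafacial on both partners (in the stepwise limit a 6-endo-trig Michael closure C5→C4). C10 is set by the catalyst, whose aryl group covers one quinone face; C5 follows from cis addition across C5=C10; C4 follows from the E diene geometry under endo approach, which places the inside CH3 syn and the outside CH2OTBS anti to C20. The step needs regioselectivity, which is secured because the silyloxy group and the C4 alkyl groups both make C1 the nucleophilic end while the catalyst polarises C10. Reactivity is helped by the bulky OTIPS group, which clashes with the Z-methyl in the s-trans rotamer and so favours a cisoid diene, and the hydrogen-free C10 rules out aromatisation.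

Step 5
Reactants: 8 cis-fused enedione adduct
Product: 9 trans-fused enedione (as 8 but 5α-H)
Conditions: DBU (0.3 equiv), toluene, rt; remaining 8 is separated and resubmitted
Reagents that add atoms: none
Why: Base-mediated epimerisation through the C5=C6 dienolate, in which C5 is the only exchangeable stereocentre, protonation on the α face avoids the β methyl groups on C4 and C10, the trans-fused isomer should also be the more stable one, and the intact TIPS enol ether blocks retro-Michael opening of ring A.

Step 6
Reactants: 9 trans-fused enedione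
Product: 10 7α,8α-epoxy-6,9-dione
Conditions: t-BuOOH (decane), DBU, CH2Cl2, 0 °C
Reagents that add atoms: tert-butyl hydroperoxide, CC(C)(C)OO
Why: Weitz–Scheffer epoxidation attacks only the electron-poor C7=C8 bond (the enol ether is inert to peroxide anion), and axial attack at C7 on the α face, opposite the axial C20, sets C7 and C8 with oxygen α and C23 β.

Step 7
Reactants: 10 7α,8α-epoxy-6,9-dione
Product: 11 8α-hydroxy-6,9-dione
Conditions: (PhSe)2, NaBH4, EtOH, 0 °C; AcOH; then 10, 0 °C → rt
Reagents that add atoms: none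
Why: Organoselenium reduction of an α,β-epoxy ketone, in which phenylselenide opens the epoxide by SN2 attack at the secondary C7 (α to C6=O) rather than at the quaternary C8 and a second selenide removes selenium, so the C8–O bond keeps its α configuration and the buffered medium avoids dehydration.

Step 8
Reactants: 11 8α-hydroxy-6,9-dione; 12 (triphenylphosphoranylidene)ketene
Product: 14 Δ9(11)-butenolide (12,8α-olide; 6-ketone), via ester ylide 13 (not isolated)
Conditions: toluene, reflux
Reagents that add atoms: none
Why: Known butenolide synthesis from α-hydroxy ketones, in which the 8-OH adds to the cumulated ylide and 13 closes by intramolecular Wittig reaction on the adjacent C9 ketone (five-membered ring) while the C6 ketone is out of reach of the equatorial ester arm, and the neutral medium spares the β-acyloxy ketone.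

Step 9
Reactants: 14 Δ9(11)-butenolide
Product: 15 saturated 12,8α-olide (9α-H; 6-ketone)
Conditions: H2 (5 bar), 5 % Rh/Al2O3, EtOAc, rt
Reagents that add atoms: none
Why: Heterogeneous hydrogenation of the conjugated C9=C11 bond from the α face, because the axial C20 and C23 cover the β face, sets 9α-H (C11 β, trans-fused lactone); rhodium limits allylic C8–O hydrogenolysis, and the hindered TIPS enol ether next to quaternary C4 should react far more slowly.

Step 10
Reactants: 15 saturated 12,8α-olide (6-ketone)
Product: 16 6α-hydroxy-12,8α-olide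
Conditions: SmI2 (3 equiv), H2O, THF, 0 °C
Reagents that add atoms: none
Why: Single-electron ketone reduction gives the more stable equatorial 6α-alcohol, as dissolving-metal reductions do for ketones whose axial position faces two syn-axial methyl groups (here C20 and C21) where hydrides give the axial alcohol; five-membered lactones, silyl ethers and enol ethers are inert to SmI2–H2O.

Step 11
Reactants: 16 6α-hydroxy-12,8α-olide
Product: 17 6α,22-dihydroxy-2-oxo-12,8α-olide
Conditions: 48 % aq. HF, MeCN, 0 °C → rt
Reagents that add atoms: none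
Why: Acidic fluoride desilylation cleaves the enol ether (protonation at C3 gives the C2 ketone) and the primary TBS ether together, and unveiling the C2 ketone only after C6 is an alcohol removes the retro-Michael pathways of a 2,6-dione.

Step 12
Reactants: 17 6α,22-dihydroxy-2-oxo-12,8α-olide
Product: 19 6α,22-dihydroxy-12,8α-olide (C2 = CH2), via tosylhydrazone 18 (not isolated)
Conditions: TsNHNH2, EtOH, 50 °C; evaporate; catecholborane, CHCl3, −10 °C → rt; NaOAc·3H2O, reflux
Reagents that add atoms: p-toluenesulfonohydrazide, Cc1ccc(cc1)S(=O)(=O)NN (its atoms stay only in 18)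
Why: Caglioti-type deoxygenation, in which the only ketone forms 18, the borane reduces the C=N bond and acetate triggers loss of sulfinate and N2 to leave CH2, with lactone and alcohols unaffected and no stereocentre involved.

Step 13
Reactants: 19 6α,22-dihydroxy-12,8α-olide
Product: 20 6α,8α,22-trihydroxy N,N-dimethyl-12-amide
Conditions: AlMe3, Me2NH (2 M in THF), CH2Cl2, 0 → 40 °C; Rochelle salt work-up
Reagents that add atoms: dimethylamine, CNC
Why: Aluminium-amide aminolysis of a γ-lactone attacks the unhindered C12 carbonyl and frees the tertiary 8α-OH without breaking C8–O, so its configuration is kept.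

Step 14
Reactants: 20 6α,8α,22-trihydroxy N,N-dimethyl-12-amide
Product: 21 6α,8α,22-tris(triethylsilyl) ether of 20
Conditions: TESOTf (5 equiv), 2,6-lutidine, CH2Cl2, −78 → 0 °C
Reagents that add atoms: triethylsilyl triflate, CC[Si](CC)(CC)OS(=O)(=O)C(F)(F)F
Why: Silyl triflate with lutidine is strong enough for the tertiary 8-OH, the hindered 6α-OH and the neopentyl 22-OH, and blocking 8-OH prevents tetrahydrofuran formation once C12 carries a leaving group.

Step 15
Reactants: 21 tris-TES amide
Product: 22 tris-TES 12-alcohol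
Conditions: LiEt3BH, THF, 0 °C → rt
Reagents that add atoms: none
Why: Lithium triethylborohydride reduces N,N-dimethylamides with C–N cleavage to primary alcohols, and silyl ethers are stable to it.

Step 16
Reactants: 22 tris-TES 12-alcohol
Product: 23 tris-TES 12-iodide
Conditions: I2, PPh3, imidazole, CH2Cl2, 0 °C, dark
Reagents that add atoms: iodine, II
Why: Appel-type iodination converts the only free, primary and unhindered alcohol by SN2 displacement.

Step 17
Reactants: 24 methyl (2R)-oxirane-2-carboxylate; 25 1-propynyllithium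
Product: 26 methyl (2R)-2-hydroxyhex-4-ynoate
Conditions: 25, BF3·OEt2, THF, −78 °C; then 24, −78 °C
Reagents that add atoms: none
Why: BF3-assisted epoxide alkynylation opens the oxirane at its CH2 carbon (the future C15) faster than the ester is attacked at −78 °C, so the C16–O stereocentre from the chiral pool is untouched and stays R.

Step 18
Reactants: 26 methyl (2R)-2-hydroxyhex-4-ynoate
Product: 27 methyl (2R)-2-(tert-butyldimethylsilyloxy)hex-4-ynoate
Conditions: TBSCl, imidazole, DMF, rt
Reagents that add atoms: tert-butyldimethylsilyl chloride, CC(C)(C)[Si](C)(C)Cl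
Why: Standard silylation of a secondary alcohol removes the acidic proton and shields the neighbouring ester for the hydrometalation.

Step 19
Reactants: 27 methyl (2R)-2-(tert-butyldimethylsilyloxy)hex-4-ynoate
Product: 29 methyl (2R,4E)-2-(tert-butyldimethylsilyloxy)-5-iodohex-4-enoate, via alkenylzirconocene 28 (not isolated)
Conditions: Cp2Zr(H)Cl, THF, rt, dark; then I2, 0 °C
Reagents that add atoms: iodine, II; zirconocene chloride hydride, [H][Zr](Cl)(C1C=CC=C1)C1C=CC=C1 (zirconium stays only in 28)
Why: Hydrozirconation–iodination, in which syn addition of Zr–H should place zirconium on the less hindered, methyl-bearing C13 and iodinolysis with retention gives the E iodide (C15 cis to the methyl group), with the alkyne reacting faster than the shielded α-silyloxy ester.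

Step 20
Reactants: 29 methyl (2R,4E)-2-(tert-butyldimethylsilyloxy)-5-iodohex-4-enoate
Product: 31 (3R,5E)-3-(tert-butyldimethylsilyloxy)-6-iodohept-5-en-2-one, via Weinreb amide 30 (not isolated)
Conditions: MeNH(OMe)·HCl, i-PrMgCl, THF, −20 °C; then MeMgBr, −20 → 0 °C
Reagents that add atoms: methylmagnesium bromide, C[Mg]Br; N,O-dimethylhydroxylamine hydrochloride, CNOC.Cl (its atoms stay only in 30)
Why: One-pot Weinreb ketone synthesis as in step 2; an unactivated alkenyl iodide does not exchange with i-PrMgCl at −20 °C, and the α-silyloxy centre is not enolised under these conditions.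

Step 21
Reactants: 31 (3R,5E)-3-(tert-butyldimethylsilyloxy)-6-iodohept-5-en-2-one
Product: 32 (3R,5E)-3-hydroxy-6-iodohept-5-en-2-one
Conditions: 48 % aq. HF, MeCN, 0 °C
Reagents that add atoms: none
Why: Acidic desilylation frees the α-hydroxy ketone without the base that could enolise C16.

Step 22
Reactants: 32 (3R,5E)-3-hydroxy-6-iodohept-5-en-2-one; 12 (triphenylphosphoranylidene)ketene
Product: 34 (5R)-5-[(2E)-3-iodobut-2-en-1-yl]-4-methylfuran-2(5H)-one, via ester ylide 33 (not isolated)
Conditions: toluene, 80 °C
Reagents that add atoms: none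
Why: The same addition and intramolecular Wittig sequence as in step 8, here on an unhindered secondary α-hydroxy methyl ketone, builds C18–C19 and the C17=C18 bond under neutral conditions that leave C16 and the alkenyl iodide unchanged.

Step 23
Reactants: 23 tris-TES 12-iodide; 34 (5R)-5-[(2E)-3-iodobut-2-en-1-yl]-4-methylfuran-2(5H)-one
Product: 36 6,8,22-tris(triethylsilyl) ether of the target, via alkylzinc iodide 35 (not isolated)
Conditions: Zn dust, LiCl, THF, 40 °C; then 34, PdCl2(dppf) (5 mol %), THF, rt
Reagents that add atoms: zinc, [Zn] (stays only in 35)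
Why: Negishi sp3–sp2 coupling forms C12–C13 with retention of the E alkene geometry, and the non-basic organozinc reagent does not deprotonate the butenolide at C16.

Step 24
Reactants: 36 6,8,22-tris(triethylsilyl) ether of the target
Product: 37 CNP0147582.1 (target; 4R,5R,6S,8R,9R,10S,16R; 13E)
Conditions: HF·pyridine, pyridine, THF, 0 °C → rt
Reagents that add atoms: none
Why: Buffered fluoride desilylation removes all three TES groups without base (no C16 epimerisation) and without strong acid (no dehydration at C8 and no attack of 8-OH on C13=C14).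

Compound list
1 | 1-(tert-butyldimethylsilyloxy)propan-2-one | CC(=O)CO[Si](C)(C)C(C)(C)C | starting material
2 | ethyl (triphenylphosphoranylidene)acetate | CCOC(=O)C=P(c1ccccc1)(c1ccccc1)c1ccccc1 | starting material
3 | ethyl (E)-4-(tert-butyldimethylsilyloxy)-3-methylbut-2-enoate | CCOC(=O)/C=C(\C)CO[Si](C)(C)C(C)(C)C | intermediate
4 | (E)-4-(tert-butyldimethylsilyloxy)-N-methoxy-N,3-dimethylbut-2-enamide | CON(C)C(=O)/C=C(\C)CO[Si](C)(C)C(C)(C)C | intermediate
5 | (E)-5-(tert-butyldimethylsilyloxy)-4-methylpent-3-en-2-one | CC(=O)/C=C(\C)CO[Si](C)(C)C(C)(C)C | intermediate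
6 | (E)-5-(tert-butyldimethylsilyloxy)-4-methyl-2-(triisopropylsilyloxy)penta-1,3-diene | C=C(O[Si](C(C)C)(C(C)C)C(C)C)/C=C(\C)CO[Si](C)(C)C(C)(C)C | intermediate
7 | 2,6-dimethyl-1,4-benzoquinone | CC1=CC(=O)C=C(C)C1=O | starting material
8 | cis-fused enedione adduct (5β-H) | O=C1[C@@]2(C)CC(O[Si](C(C)C)(C(C)C)C(C)C)=C[C@@](C)(CO[Si](C)(C)C(C)(C)C)[C@H]2C(=O)C=C1C | intermediate
9 | trans-fused enedione (5α-H) | O=C1[C@@]2(C)CC(O[Si](C(C)C)(C(C)C)C(C)C)=C[C@@](C)(CO[Si](C)(C)C(C)(C)C)[C@@H]2C(=O)C=C1C | intermediate
10 | 7α,8α-epoxy-6,9-dione | O=C1[C@@]2(C)CC(O[Si](C(C)C)(C(C)C)C(C)C)=C[C@@](C)(CO[Si](C)(C)C(C)(C)C)[C@@H]2C(=O)[C@H]3O[C@@]13C | intermediate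
11 | 8α-hydroxy-6,9-dione | O=C1[C@@]2(C)CC(O[Si](C(C)C)(C(C)C)C(C)C)=C[C@@](C)(CO[Si](C)(C)C(C)(C)C)[C@@H]2C(=O)C[C@@]1(C)O | intermediate
12 | (triphenylphosphoranylidene)ketene | O=C=C=P(c1ccccc1)(c1ccccc1)c1ccccc1 | starting material
13 | 8-O-(triphenylphosphoranylidene)acetate of 11 | O=C1[C@@]2(C)CC(O[Si](C(C)C)(C(C)C)C(C)C)=C[C@@](C)(CO[Si](C)(C)C(C)(C)C)[C@@H]2C(=O)C[C@@]1(C)OC(=O)C=P(c1ccccc1)(c1ccccc1)c1ccccc1 | intermediate
14 | Δ9(11)-butenolide (12,8α-olide, 6-ketone) | O=C1C=C2[C@@]3(C)CC(O[Si](C(C)C)(C(C)C)C(C)C)=C[C@@](C)(CO[Si](C)(C)C(C)(C)C)[C@@H]3C(=O)C[C@@]2(C)O1 | intermediate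
15 | saturated 12,8α-olide (9α-H, 6-ketone) | O=C1C[C@@H]2[C@@]3(C)CC(O[Si](C(C)C)(C(C)C)C(C)C)=C[C@@](C)(CO[Si](C)(C)C(C)(C)C)[C@@H]3C(=O)C[C@@]2(C)O1 | intermediate
16 | 6α-hydroxy-12,8α-olide | O=C1C[C@@H]2[C@@]3(C)CC(O[Si](C(C)C)(C(C)C)C(C)C)=C[C@@](C)(CO[Si](C)(C)C(C)(C)C)[C@@H]3[C@@H](O)C[C@@]2(C)O1 | intermediate
17 | 6α,22-dihydroxy-2-oxo-12,8α-olide | O=C1C[C@@H]2[C@@]3(C)CC(=O)C[C@@](C)(CO)[C@@H]3[C@@H](O)C[C@@]2(C)O1 | intermediate
18 | C2 tosylhydrazone of 17 | O=C1C[C@@H]2[C@@]3(C)CC(=NNS(=O)(=O)c4ccc(C)cc4)C[C@@](C)(CO)[C@@H]3[C@@H](O)C[C@@]2(C)O1 | intermediate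
19 | 6α,22-dihydroxy-12,8α-olide | O=C1C[C@@H]2[C@@]3(C)CCC[C@@](C)(CO)[C@@H]3[C@@H](O)C[C@@]2(C)O1 | intermediate
20 | 6α,8α,22-trihydroxy N,N-dimethyl-12-amide | CN(C)C(=O)C[C@@H]1[C@@]2(C)CCC[C@@](C)(CO)[C@@H]2[C@@H](O)C[C@@]1(C)O | intermediate
21 | tris-TES amide | CN(C)C(=O)C[C@@H]1[C@@]2(C)CCC[C@@](C)(CO[Si](CC)(CC)CC)[C@@H]2[C@@H](O[Si](CC)(CC)CC)C[C@@]1(C)O[Si](CC)(CC)CC | intermediate
22 | tris-TES 12-alcohol | OCC[C@@H]1[C@@]2(C)CCC[C@@](C)(CO[Si](CC)(CC)CC)[C@@H]2[C@@H](O[Si](CC)(CC)CC)C[C@@]1(C)O[Si](CC)(CC)CC | intermediate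
23 | tris-TES 12-iodide | ICC[C@@H]1[C@@]2(C)CCC[C@@](C)(CO[Si](CC)(CC)CC)[C@@H]2[C@@H](O[Si](CC)(CC)CC)C[C@@]1(C)O[Si](CC)(CC)CC | intermediate
24 | methyl (2R)-oxirane-2-carboxylate | COC(=O)[C@H]1CO1 | starting material
25 | 1-propynyllithium | [Li]C#CC | starting material
26 | methyl (2R)-2-hydroxyhex-4-ynoate | COC(=O)[C@H](O)CC#CC | intermediate
27 | methyl (2R)-2-(tert-butyldimethylsilyloxy)hex-4-ynoate | COC(=O)[C@H](O[Si](C)(C)C(C)(C)C)CC#CC | intermediate
28 | (E)-alkenylzirconocene chloride from 27 | COC(=O)[C@H](O[Si](C)(C)C(C)(C)C)C/C=C(\C)[Zr](Cl)(C1C=CC=C1)C1C=CC=C1 | intermediate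
29 | methyl (2R,4E)-2-(tert-butyldimethylsilyloxy)-5-iodohex-4-enoate | COC(=O)[C@H](O[Si](C)(C)C(C)(C)C)C/C=C(\C)I | intermediate
30 | (2R,4E)-2-(tert-butyldimethylsilyloxy)-5-iodo-N-methoxy-N-methylhex-4-enamide | CON(C)C(=O)[C@H](O[Si](C)(C)C(C)(C)C)C/C=C(\C)I | intermediate
31 | (3R,5E)-3-(tert-butyldimethylsilyloxy)-6-iodohept-5-en-2-one | CC(=O)[C@H](O[Si](C)(C)C(C)(C)C)C/C=C(\C)I | intermediate
32 | (3R,5E)-3-hydroxy-6-iodohept-5-en-2-one | CC(=O)[C@H](O)C/C=C(\C)I | intermediate
33 | O-(triphenylphosphoranylidene)acetate of 32 | CC(=O)[C@H](OC(=O)C=P(c1ccccc1)(c1ccccc1)c1ccccc1)C/C=C(\C)I | intermediate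
34 | (5R)-5-[(2E)-3-iodobut-2-en-1-yl]-4-methylfuran-2(5H)-one | CC1=CC(=O)O[C@@H]1C/C=C(\C)I | intermediate
35 | alkylzinc iodide from 23 | I[Zn]CC[C@@H]1[C@@]2(C)CCC[C@@](C)(CO[Si](CC)(CC)CC)[C@@H]2[C@@H](O[Si](CC)(CC)CC)C[C@@]1(C)O[Si](CC)(CC)CC | intermediate
36 | 6,8,22-tris(triethylsilyl) ether of the target | CC1=CC(=O)O[C@@H]1C/C=C(\C)CC[C@@H]1[C@@]2(C)CCC[C@@](C)(CO[Si](CC)(CC)CC)[C@@H]2[C@@H](O[Si](CC)(CC)CC)C[C@@]1(C)O[Si](CC)(CC)CC | intermediate
37 | CNP0147582.1 | CC1=CC(=O)O[C@@H]1C/C=C(\C)CC[C@@H]1[C@@]2(C)CCC[C@@](C)(CO)[C@@H]2[C@@H](O)C[C@@]1(C)O | target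

Total steps: 24. Longest linear sequence: 18 (steps 1–16, 23 and 24); the butenolide branch (steps 17–22) runs in parallel.

Steps most likely to fail

Step 4. The Z-methyl keeps the diene twisted, so cycloaddition may be slower than acid-induced loss of the enol silane. In a stepwise course, rotation about C3–C4 in the silyloxyallyl cation may erode the C4 configuration, and face selection at C10 may drop as well. The fallback sets out from 6 and 7 and gives up asymmetric catalysis. The cycloaddition is run as a racemic reaction with the achiral mixed Lewis acid AlBr3/AlMe3 (toluene/CH2Cl2, about −5 °C). This protocol is established for 4,4-disubstituted 2-silyloxydienes and hindered cyclic enones, and it should bind the same open C6 carbonyl and so keep the regiochemistry. It should give 8 together with the mirror-image adduct F1. The two are separated by preparative chromatography on a chiral stationary phase, F1 is discarded, and the route is rejoined at 8.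

Step 8. Addition of the hindered tertiary alcohol to the cumulated ylide may be slow. Oxaphosphetane formation at a ketone between two quaternary carbons may also stall, so that thermal loss of water from the β-hydroxy ketone takes over. The fallback sets out from 11 and replaces the bulky phosphonium ylide by a smaller, more nucleophilic phosphonate carbanion built up stepwise. Bromoacetyl bromide and pyridine (CH2Cl2, 0 °C) should give the 8-O-bromoacetate F2. An Arbuzov reaction with triethyl phosphite should give the 8-O-(diethylphosphono)acetate F3. LiCl/DBU in MeCN (Masamune–Roush conditions) should then close the ring by intramolecular Horner–Wadsworth–Emmons reaction, and the route is rejoined at 14.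

Step 5. The cis/trans equilibrium of the flattened enedione may not lie far enough on the trans side, so that much material stays cis-fused. The fallback sets out from 8 and changes from thermodynamic to kinetic control. Irreversible deprotonation with KHMDS (THF, −78 °C) should give the potassium C5=C6 dienolate F4. Inverse quenching into cold AcOH/THF protonates C5 from the α face, the one not covered by C20 and C21. The product is taken on without delay, and the route is rejoined at 9.

Further compounds
F1 | step 4 | mirror-image adduct (enantiomer of 8) | O=C1[C@]2(C)CC(O[Si](C(C)C)(C(C)C)C(C)C)=C[C@](C)(CO[Si](C)(C)C(C)(C)C)[C@@H]2C(=O)C=C1C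
F2 | step 8 | 8-O-bromoacetate of 11 | O=C1[C@@]2(C)CC(O[Si](C(C)C)(C(C)C)C(C)C)=C[C@@](C)(CO[Si](C)(C)C(C)(C)C)[C@@H]2C(=O)C[C@@]1(C)OC(=O)CBr
F3 | step 8 | 8-O-(diethylphosphono)acetate of 11 | O=C1[C@@]2(C)CC(O[Si](C(C)C)(C(C)C)C(C)C)=C[C@@](C)(CO[Si](C)(C)C(C)(C)C)[C@@H]2C(=O)C[C@@]1(C)OC(=O)CP(=O)(OCC)OCC
F4 | step 5 | potassium C5=C6 dienolate of 8 | [K+].O=C1[C@@]2(C)CC(O[Si](C(C)C)(C(C)C)C(C)C)=C[C@@](C)(CO[Si](C)(C)C(C)(C)C)C2=C([O-])C=C1C
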